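(The rate constants were drawn at random within sensible limits; no experiment stands behind them.)

These flasks share a charge and a time and differ in temperature, so the cold end risks stopping too early and the hot end too late. Before charging the next run I wanted a test that shows when a sample stands on the late side.

common to all: starting material 0.050 M; reagent 0.900 equiv; second substrate 0.500 equiv; protic impurity 0.0100 M; time 3.0 h
- beta: temperature 75 °C
- alpha: temperature 0 °C
- zeta: temperature 25 °C
- theta: temperature 50 °C

    second substrate + reagent → second product (k1 = 4.15 L mol⁻¹ h⁻¹, Ea1 = 58.0 kJ mol⁻¹)
    starting material + reagent → target (k2 = 3.72 L mol⁻¹ h⁻¹, Ea2 = 54.0 kJ mol⁻¹)
    starting material + second substrate → cross product (k3 = 15.6 L mol⁻¹ h⁻¹, Ea3 = 60.0 kJ mol⁻¹)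
    reagent + target → over-reaction product (k4 = 1.12 L mol⁻¹ h⁻¹, Ea4 = 58.0 kJ mol⁻¹)
    starting material + protic impurity → quenched substrate (k5 = 3.48 L mol⁻¹ h⁻¹, Ea5 = 56.0 kJ mol⁻¹)
    starting material + target → side product (k6 = 1.32 L mol⁻¹ h⁻¹, Ea6 = 54.0 kJ mol⁻¹)
    (constants at 0 °C)

- a species is counted by the starting material in it: one side product counts as two
- the constants hold at 0 °C; other temperatures follow from the activation energies

- which flask leads in amount of target, in percent of the starting material charged ("all alike" within 1.5 percentage points) (beta / alpha / zeta / theta / all alike)
- how much target is there at the end, in percent of the starting material charged: beta
- how much target is there at the end, in percent of the starting material charged: alpha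
- how much target is there at the end, in percent of the starting material charged: zeta
- how much target is there at the end, in percent of the starting material charged: theta

Of the things reagent does here, two bear directly on target: it makes target from starting material, and it destroys target to give over-reaction product. I divided the rate of destruction by the rate of making. Reagent stands in both rates and cancels, time drops out, and what is left is a ratio of two constants multiplied by target over starting material. The two rates are equal when target stands to starting material at 3.32 at 0 °C, and I call this the crossing ratio.

The over-reaction step has the higher activation energy, by 4.00 kJ mol⁻¹, so the crossing ratio lies below that value in each warmer flask. The side product step takes target as well, so a sample whose ratio stands above the crossing ratio of its own temperature has target falling. Below that ratio the test gives no verdict.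

By hand I could say which side each extreme would end on, though not how high target would stand. At the full charge of reagent in alpha, target has a half-life against over-reaction of 13.8 h, longer than the 3.0 h allowed. Starting material has a half-life against reagent of 4.14 h, also longer than that time. So I expected alpha to end below the crossing ratio.

The over-reaction step shares its activation energy with the step that makes second product, so its constant rises by 250 times in beta. The half-life of target at the full charge of reagent then falls to 0.0561 h, far shorter than the time allowed. So I expected beta to end well past the crossing. I would not have charged either extreme again, but my reckoning did not choose between zeta and theta.

The forecast did choose. It named zeta at 23.5 %, with 19.7 % in alpha, 11 % in theta and 4.5 % in beta, and its ground for the hot flasks was this: “Leftover reagent then consumes target”.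

The simulation puts zeta ahead with 23.6 %, against 20.5 % in alpha, 9.13 % in theta and 2.06 % in beta. In zeta the closing ratio of target to starting material is 5.43, above even the crossing ratio of 0 °C, and zeta left ten times as long holds 7.12 % target. In alpha the closing ratio is 0.545, below the crossing ratio, and alpha holds 23.6 % target after 30.0 h.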